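## Retrosynthetic overview

- The target comes from global acidolysis of a 4,5-bis(O-Boc-p-coumaroyl) ester. That ester is made by Steglich esterification of a quinic acid 4,5-diol in which O3 is a PMB ether and O1 and the carboxyl carbon C7 stay tied as a spiro-dioxolanone.
- Feature used: in the cyclohexane ring, C1 is a quaternary glycolic acid carbon (it bears O1 and C7) between the methylene carbons C2 and C6. C3, C4 and C5 bear three secondary oxygens (O3/O4 erythro, O4/O5 threo) that match C4, C3 and C2 of D-arabinitol.
- Key disconnection: both ring bonds at C1 (C1–C2 and C1–C6) are cut. This gives glycolic acid acetonide as a twofold carbon nucleophile and a D-arabinitol 1,5-bis-triflate as the five-carbon bis-electrophile ([5+1] spiro-annulation).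
- Ring order: the O4/O5 dioxolane (arabinitol stage) and the dioxolanone (from glycolic acid) are made first, and the cyclohexane is closed last, in one flask. The dioxolane is opened before acylation and the dioxolanone only in the final step.

Key step: step 7

Remark on numbering: quinic acid is numbered as the SMILES requires. O3 (free in the target) is cis to O4 and O1; O5 is trans to O4 and lies on the same face as C7.

## Route

Step 1
Reactants: 1 D-arabinitol
Product: 2 1,5-bis-O-(tert-butyldiphenylsilyl)-D-arabinitol
Conditions: TBDPSCl (2.1 equiv), imidazole, DMF, 0 °C to rt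
Reagents that add atoms: tert-butyldiphenylsilyl chloride, CC(C)(C)[Si](Cl)(c1ccccc1)c1ccccc1
Why: Silyl ether formation with imidazole, in which the bulky chlorosilane reacts with the two primary hydroxyls much faster than with the three flanked secondary ones, and no stereocentre is touched.

Step 2
Reactants: 2 1,5-bis-O-(tert-butyldiphenylsilyl)-D-arabinitol
Product: 3 1,5-bis-O-(tert-butyldiphenylsilyl)-2,3-O-isopropylidene-D-arabinitol
Conditions: Me2C(OMe)2, TsOH·H2O (cat.), acetone, rt (equilibrating); Et3N quench
Reagents that add atoms: 2,2-dimethoxypropane, COC(C)(C)OC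
Why: Thermodynamically controlled transketalisation, in which the dioxolane on the threo pair O2/O3 carries its two large substituents trans, the erythro pair O3/O4 would give a cis-disubstituted dioxolane and O2/O4 a dioxane with an axial methyl group, so equilibration should funnel the triol into 3 and leave only O4–H free.

Step 3
Reactants: 3 1,5-bis-O-(tert-butyldiphenylsilyl)-2,3-O-isopropylidene-D-arabinitol; 4 4-methoxybenzyl chloride
Product: 5 1,5-bis-O-(tert-butyldiphenylsilyl)-2,3-O-isopropylidene-4-O-(4-methoxybenzyl)-D-arabinitol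
Conditions: NaH, THF–DMF, 0 °C to rt
Reagents that add atoms: none
Why: Williamson ether synthesis on the only free hydroxyl, with TBDPS chosen because it resists alkoxide-induced 1,2-silyl migration and the acetonide inert to base.

Step 4
Reactants: 5 1,5-bis-O-(tert-butyldiphenylsilyl)-2,3-O-isopropylidene-4-O-(4-methoxybenzyl)-D-arabinitol
Product: 6 2,3-O-isopropylidene-4-O-(4-methoxybenzyl)-D-arabinitol
Conditions: Bu4NF·3H2O (2.5 equiv), THF, 0 °C to rt
Reagents that add atoms: none
Why: Fluoride-induced desilylation driven by the strong Si–F bond, to which the PMB ether and the acetonide are inert.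

Step 5
Reactants: 6 2,3-O-isopropylidene-4-O-(4-methoxybenzyl)-D-arabinitol
Product: 7 2,3-O-isopropylidene-4-O-(4-methoxybenzyl)-1,5-bis-O-(trifluoromethanesulfonyl)-D-arabinitol
Conditions: 6 added to Tf2O (2.5 equiv), 2,6-lutidine, CH2Cl2, −78 to −30 °C; cold NaHCO3 wash, short silica plug, used at once
Reagents that add atoms: trifluoromethanesulfonic anhydride, O=S(=O)(OS(=O)(=O)C(F)(F)F)C(F)(F)F
Why: O-Sulfonylation of both primary alcohols with a hindered non-nucleophilic pyridine base, triflates being needed because both carbons are deactivated towards SN2 by a β-oxygen, and inverse addition to excess anhydride keeps any hydroxy-triflate from closing a cyclic ether.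

Step 6
Reactants: 8 glycolic acid
Product: 9 2,2-dimethyl-1,3-dioxolan-4-one
Conditions: Me2C(OMe)2, TsOH·H2O (cat.), CH2Cl2, reflux through 4 Å molecular sieves; distillation
Reagents that add atoms: 2,2-dimethoxypropane, COC(C)(C)OC
Why: Acid-catalysed transketalisation of an α-hydroxy acid to the five-membered acylal, driven by removal of methanol.

Step 7
Reactants: 7 2,3-O-isopropylidene-4-O-(4-methoxybenzyl)-1,5-bis-O-(trifluoromethanesulfonyl)-D-arabinitol; 9 2,2-dimethyl-1,3-dioxolan-4-one
Product: 12 4,5-O-isopropylidene-3-O-(4-methoxybenzyl)quinic acid 1,7-acetonide (spiro-1,3-dioxolan-4-one), via C6-linked monotriflate 10 (not isolated), via C2-linked monotriflate 11 (not isolated)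
Conditions: 7 and 9 (1.05 equiv) in THF (0.01 M), −78 °C; KN(SiMe3)2 (2.1 equiv, toluene solution) by syringe pump; −78 to −40 °C; pH 7 buffer quench
Reagents that add atoms: none
Why: Proposed new method: each portion of KN(SiMe3)2 entering the cold mixture deprotonates the most acidic C–H present, first C5–H of 9, whose enolate carbon displaces one primary triflate of 7 by SN2 to give 10 or 11 (they differ only in which CH2 reacted first, and their new C–H stereocentre is erased again), then the remaining C5–H of 10 or 11, whose enolate carbon displaces the second triflate within the same molecule. The closest known reactions are the stepwise C5-dialkylation of glycolate-derived 1,3-dioxolan-4-one enolates and the [5+1] carbocyclisation of sugar-derived 1,5-bis-electrophiles with malonate or dithiane carbanions, and only their combination in one spiro-annulation is without precedent. The cyclohexane closes in the 6-(enolexo)-exo-tet mode, which Baldwin's rules for enolates allow, and carbon rather than oxygen attacks because O-alkylation would need an eight-membered ring. C3, C4 and C5 cannot change because substitution takes place only at CH2 carbons, so C1 is the single new stereocentre, and it is governed by the chair-like transition state that the trans-fused O4/O5 dioxolane enforces (O4 and O5 equatorial, O3-PMB axial): the bare ring oxygen O1 can lie pseudo-axial next to O3, whereas the C7–O–K terminus and its solvent shell would be pushed over the ring against the axial PMB ether, so C7 should end up equatorial and O1 axial, cis to O3 as in quinic acid. Potassium is chosen over lithium so that no chelate between the enolate oxygen and O3 can turn this preference around, and this facial selectivity is the open point of the route. The step also needs substitution to beat elimination, ether participation and oligomerisation, which is secured by triflates that react at −78 °C despite the β-oxygens, by the trans-dioxolane that would force attack of the PMB ether oxygen O3 on C6 through a strained trans-fused bicyclo[3.3.0] oxonium ion, and by high dilution with the base as limiting reagent.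

Step 8
Reactants: 12 4,5-O-isopropylidene-3-O-(4-methoxybenzyl)quinic acid 1,7-acetonide
Product: 13 3-O-(4-methoxybenzyl)quinic acid 1,7-acetonide (free 4,5-diol)
Conditions: AcOH–H2O–THF (3:1:1), rt, stopped when 12 is consumed
Reagents that add atoms: none
Why: Selective acid-catalysed ketal hydrolysis, in which the dioxolane trans-fused to the cyclohexane is strained and has two basic ether oxygens and so opens in aqueous acetic acid, the spiro-dioxolanone is an acylal with weakly basic oxygens that normally needs aqueous mineral acid or CF3CO2H, the PMB ether is inert, and keeping O1 and C7 tied prevents the 1,5-lactonisation and carboxyl activation that a free hydroxy acid would suffer in step 10.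

Step 9
Reactants: 14 p-coumaric acid
Product: 15 (E)-4-(tert-butoxycarbonyloxy)cinnamic acid
Conditions: Boc2O (1.2 equiv), NaOH (2 equiv), THF–H2O, 0 °C; then 1 M HCl to pH 3 at 0 °C
Reagents that add atoms: di-tert-butyl dicarbonate, CC(C)(C)OC(=O)OC(=O)OC(C)(C)C
Why: Schotten–Baumann-type O-acylation in which the phenoxide is the better nucleophile and any mixed anhydride formed at the carboxylate is hydrolysed back, so only the phenol ends up masked and the E alkene is untouched.

Step 10
Reactants: 13 3-O-(4-methoxybenzyl)quinic acid 1,7-acetonide; 15 (E)-4-(tert-butoxycarbonyloxy)cinnamic acid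
Product: 16 4,5-bis-O-[(E)-4-(tert-butoxycarbonyloxy)cinnamoyl]-3-O-(4-methoxybenzyl)quinic acid 1,7-acetonide
Conditions: 15 (3 equiv), EDC·HCl (3.2 equiv), DMAP, CH2Cl2, 0 °C to rt, in the dark
Reagents that add atoms: none
Why: Steglich esterification of the only two free hydroxyls, both equatorial and secondary, under neutral activation that spares the acid-sensitive aryl tert-butyl carbonate (which an HCl-releasing acid chloride preparation would endanger), with no C–O bond at a ring carbon broken.

Step 11
Reactants: 16 4,5-bis-O-[(E)-4-(tert-butoxycarbonyloxy)cinnamoyl]-3-O-(4-methoxybenzyl)quinic acid 1,7-acetonide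
Product: 17 target
Conditions: CF3CO2H–H2O (9:1), anisole (10 equiv), 0 °C to rt, in the dark; evaporation, reversed-phase chromatography
Reagents that add atoms: none
Why: Global acidolysis in which CF3CO2H ionises the PMB ether and both tert-butyl carbonates (cations taken up by anisole or lost as alkene) and water hydrolyses the acylal, while the cinnamate esters and all ring stereocentres stay intact, acyl migration to O3 is slow in acid, and lactonisation is excluded because O5 is acylated and O3 lies trans to C7.

## Compound list

1 | D-arabinitol | OC[C@@H](O)[C@H](O)[C@H](O)CO | starting material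
2 | 1,5-bis-O-(tert-butyldiphenylsilyl)-D-arabinitol | CC(C)(C)[Si](c1ccccc1)(c1ccccc1)OC[C@@H](O)[C@H](O)[C@H](O)CO[Si](c1ccccc1)(c1ccccc1)C(C)(C)C | intermediate
3 | 1,5-bis-O-(tert-butyldiphenylsilyl)-2,3-O-isopropylidene-D-arabinitol (trans-dioxolane on the threo pair, O4–H free) | CC(C)(C)[Si](c1ccccc1)(c1ccccc1)OC[C@@H](O)[C@H]2OC(C)(C)O[C@@H]2CO[Si](c1ccccc1)(c1ccccc1)C(C)(C)C | intermediate
4 | 4-methoxybenzyl chloride | COc1ccc(CCl)cc1 | starting material
5 | 1,5-bis-O-(tert-butyldiphenylsilyl)-2,3-O-isopropylidene-4-O-(4-methoxybenzyl)-D-arabinitol | CC(C)(C)[Si](c1ccccc1)(c1ccccc1)OC[C@@H](OCc1ccc(OC)cc1)[C@H]2OC(C)(C)O[C@@H]2CO[Si](c1ccccc1)(c1ccccc1)C(C)(C)C | intermediate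
6 | 2,3-O-isopropylidene-4-O-(4-methoxybenzyl)-D-arabinitol | OC[C@@H](OCc1ccc(OC)cc1)[C@H]2OC(C)(C)O[C@@H]2CO | intermediate
7 | 2,3-O-isopropylidene-4-O-(4-methoxybenzyl)-1,5-bis-O-(trifluoromethanesulfonyl)-D-arabinitol | FC(F)(F)S(=O)(=O)OC[C@@H](OCc1ccc(OC)cc1)[C@H]2OC(C)(C)O[C@@H]2COS(=O)(=O)C(F)(F)F | intermediate
8 | glycolic acid | OCC(=O)O | starting material
9 | 2,2-dimethyl-1,3-dioxolan-4-one | CC1(C)OCC(=O)O1 | intermediate
10 | C6-linked monotriflate: dioxolanone C5 bonded to arabinitol C1 (future C6), triflate left on arabinitol C5 (future C2), both epimers at dioxolanone C5 | FC(F)(F)S(=O)(=O)OC[C@@H](OCc1ccc(OC)cc1)[C@H]2OC(C)(C)O[C@@H]2CC3OC(C)(C)OC3=O | intermediate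
11 | C2-linked monotriflate: dioxolanone C5 bonded to arabinitol C5 (future C2), triflate left on arabinitol C1 (future C6), both epimers at dioxolanone C5 | O=C1OC(C)(C)OC1C[C@@H](OCc2ccc(OC)cc2)[C@H]3OC(C)(C)O[C@@H]3COS(=O)(=O)C(F)(F)F | intermediate
12 | 4,5-O-isopropylidene-3-O-(4-methoxybenzyl)quinic acid 1,7-acetonide (spiro-dioxolanone; O1, O3, O4 on one ring face, O5 and C7 on the other) | CC1(C)O[C@@H]2[C@H](OCc3ccc(OC)cc3)C[C@]4(OC(C)(C)OC4=O)C[C@H]2O1 | intermediate
13 | 3-O-(4-methoxybenzyl)quinic acid 1,7-acetonide (4,5-diol free) | O[C@@H]1[C@H](OCc2ccc(OC)cc2)C[C@]3(OC(C)(C)OC3=O)C[C@H]1O | intermediate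
14 | p-coumaric acid | O=C(O)/C=C/c1ccc(O)cc1 | starting material
15 | (E)-4-(tert-butoxycarbonyloxy)cinnamic acid | O=C(O)/C=C/c1ccc(OC(=O)OC(C)(C)C)cc1 | intermediate
16 | 4,5-bis-O-[(E)-4-(tert-butoxycarbonyloxy)cinnamoyl]-3-O-(4-methoxybenzyl)quinic acid 1,7-acetonide | O=C(/C=C/c1ccc(OC(=O)OC(C)(C)C)cc1)O[C@@H]1[C@H](OCc2ccc(OC)cc2)C[C@]3(OC(C)(C)OC3=O)C[C@H]1OC(=O)/C=C/c1ccc(OC(=O)OC(C)(C)C)cc1 | intermediate
17 | target | O=C(/C=C/c1ccc(O)cc1)O[C@@H]1[C@H](O)C[C@@](O)(C(=O)O)C[C@H]1OC(=O)/C=C/c1ccc(O)cc1 | target

## Step count

Total step count: 11.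
Longest linear sequence: 9 steps (steps 1, 2, 3, 4, 5, 7, 8, 10, 11).

## Steps most likely to fail

**1. Step 7.**
What may go wrong:
- self-condensation of the glycolate enolate;
- base-induced elimination at the triflates;
- intermolecular oligomerisation;
- poor facial selectivity at C1 during ring closure.

Fallback (known chemistry), from 6 back to 12. The C1 synthon is changed from a glycolate enolate to an acyl anion equivalent, and O1 and C7 are added afterwards.
- TsCl in pyridine converts 6 into the 1,5-bis-tosylate F1.
- 2-Lithio-1,3-dithiane (1,3-dithiane, n-BuLi, THF–DMPU) displaces one tosylate. A second equivalent of n-BuLi metalates the 2-alkyldithiane and closes the ring. This Corey–Seebach double alkylation is the established sugar-to-carbocycle [5+1] route, and it gives the spiro-dithiane F2.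
- MeI and CaCO3 in aqueous MeCN unmask the cyclohexanone F3.
- CH2=CHMgBr with CeCl3 at −78 °C adds from the equatorial direction, because the axial trajectory is blocked by the syn-axial O3-PMB group. This gives the vinyl carbinol F4 with O1 axial.
- Ozonolysis (O3, then Me2S) gives the α-hydroxy aldehyde F5.
- Pinnick oxidation (NaClO2, NaH2PO4, 2-methyl-2-butene) gives the hydroxy acid F6.
- Me2C(OMe)2 with pyridinium p-toluenesulfonate closes the dioxolanone to 12.

**2. Step 8.**
What may go wrong: concurrent hydrolysis of the spiro-dioxolanone, followed by lactonisation of the freed carboxyl onto O5.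

Fallback, from 12 to 17. The acid-based differentiation of the two ketals is replaced by a base/acid differentiation.
- 4-Methoxybenzyl alcohol with catalytic NaH in THF at 0 °C attacks only the lactone carbonyl of 12 (acyl transfer with loss of acetone; the diol acetonide is inert to base). This gives 4-methoxybenzyl 4,5-O-isopropylidene-3-O-(4-methoxybenzyl)quinate F7.
- Aqueous acetic acid then has a single ketal to cleave and gives the triol ester F8.
- Steglich esterification with 15 acylates the two secondary hydroxyls and leaves the hindered tertiary O1–H, giving the diester F9.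
- CF3CO2H with anisole in CH2Cl2 removes the PMB ether, the PMB ester and both Boc groups to give 17.

**3. Step 11.**
What may go wrong: Friedel–Crafts benzylation of the freed phenol rings by the 4-methoxybenzyl cation, or migration of the O4 acyl group to O3 during long acid exposure and work-up.

Fallback, from 16 to 17. The PMB ether is removed oxidatively instead of by acidolysis.
- DDQ in CH2Cl2–pH 7 buffer at 0 °C cleaves the PMB ether while both phenols are still masked as carbonates, so no benzyl cation is formed. This gives the 3-hydroxy compound F10.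
- A short treatment with CF3CO2H–H2O then removes only the Boc groups and the dioxolanone, giving 17.

## Further compounds

F1 | step 7 | 2,3-O-isopropylidene-4-O-(4-methoxybenzyl)-1,5-bis-O-(p-toluenesulfonyl)-D-arabinitol | Cc1ccc(cc1)S(=O)(=O)OC[C@@H](OCc1ccc(OC)cc1)[C@H]2OC(C)(C)O[C@@H]2COS(=O)(=O)c1ccc(C)cc1
F2 | step 7 | spiro-1,3-dithiane of (3R,4R,5R)-4,5-O-isopropylidene-3-O-(4-methoxybenzyl)-3,4,5-trihydroxycyclohexanone | CC1(C)O[C@@H]2[C@H](OCc3ccc(OC)cc3)CC4(SCCCS4)C[C@H]2O1
F3 | step 7 | (3R,4R,5R)-4,5-O-isopropylidene-3-O-(4-methoxybenzyl)-3,4,5-trihydroxycyclohexanone | CC1(C)O[C@@H]2[C@H](OCc3ccc(OC)cc3)CC(=O)C[C@H]2O1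
F4 | step 7 | 1-vinyl carbinol with O1 axial and cis to O3 | CC1(C)O[C@@H]2[C@H](OCc3ccc(OC)cc3)C[C@@](O)(C=C)C[C@H]2O1
F5 | step 7 | 4,5-O-isopropylidene-3-O-(4-methoxybenzyl)quinic aldehyde | CC1(C)O[C@@H]2[C@H](OCc3ccc(OC)cc3)C[C@@](O)(C=O)C[C@H]2O1
F6 | step 7 | 4,5-O-isopropylidene-3-O-(4-methoxybenzyl)quinic acid | CC1(C)O[C@@H]2[C@H](OCc3ccc(OC)cc3)C[C@@](O)(C(=O)O)C[C@H]2O1
F7 | step 8 | 4-methoxybenzyl 4,5-O-isopropylidene-3-O-(4-methoxybenzyl)quinate | CC1(C)O[C@@H]2[C@H](OCc3ccc(OC)cc3)C[C@@](O)(C(=O)OCc3ccc(OC)cc3)C[C@H]2O1
F8 | step 8 | 4-methoxybenzyl 3-O-(4-methoxybenzyl)quinate | O[C@@H]1[C@H](OCc2ccc(OC)cc2)C[C@@](O)(C(=O)OCc2ccc(OC)cc2)C[C@H]1O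
F9 | step 8 | 4-methoxybenzyl 4,5-bis-O-[(E)-4-(tert-butoxycarbonyloxy)cinnamoyl]-3-O-(4-methoxybenzyl)quinate | O=C(/C=C/c1ccc(OC(=O)OC(C)(C)C)cc1)O[C@@H]1[C@H](OCc2ccc(OC)cc2)C[C@@](O)(C(=O)OCc2ccc(OC)cc2)C[C@H]1OC(=O)/C=C/c1ccc(OC(=O)OC(C)(C)C)cc1
F10 | step 11 | 4,5-bis-O-[(E)-4-(tert-butoxycarbonyloxy)cinnamoyl]quinic acid 1,7-acetonide | O=C(/C=C/c1ccc(OC(=O)OC(C)(C)C)cc1)O[C@@H]1[C@H](O)C[C@]2(OC(C)(C)OC2=O)C[C@H]1OC(=O)/C=C/c1ccc(OC(=O)OC(C)(C)C)cc1
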